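## Retrosynthetic overview

1. The last bond made is the C19–O tiglate ester of (13R)-labda-8(17),14-diene-13,19-diol. The C13 carbinol is carried unchanged from (R)-nerolidol, itself made from farnesol by Sharpless epoxidation and reductive epoxide opening.
2. The C19 alcohol comes from a 3-oxo-labdadien-19-oate. The C3 oxygen is a temporary activating group (removed by Barton–McCombie deoxygenation) and the 4α-methyl is put in by α-face methylation of the bicyclic β-keto ester.
3. Key disconnection: C4–C5 and C9–C10 in one oxidative radical cascade of an acyclic β-keto ester bearing a chiral ester auxiliary. Ring A closes first (C4–C5), ring B second (C9–C10), and the C8 radical is oxidised to the exocyclic C8=C17 alkene.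
4. Enabling feature: C4 carries C19 at the acid oxidation level next to C3, which can be a ketone, so C4 is a 1,3-dicarbonyl radical site. C10 and C8 each bear a methyl (C20, C17), so both closures are 6-endo onto the CH ends (C5, C9) of two (E)-trisubstituted alkenes. The C17 methyl on C8 supplies the hydrogen lost in forming the exocyclic methylene.
5. The acyclic precursor comes from γ-alkylation of the auxiliary acetoacetate dianion with the C1 allylic bromide obtained by terminal allylic oxidation of silylated (R)-nerolidol.

Key step: step 8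

Remark (numbering): labdane numbering is used throughout (C1–C10 decalin, C11–C16 side chain, C17 on C8, C18 = 4α-methyl, C19 = 4β-carbon, C20 on C10).

Remark (assumption): the (1S,2R,5S) enantiomer of 8-phenylmenthol is chosen on the model that its phenyl ring stacks over one face of the planar, Yb-chelated dicarbonyl radical (ester C=O syn to the carbinol C–H), which should expose the face whose chair-wise closure gives the 10β-methyl series. This sense is an assumption; if the opposite series forms, the enantiomeric auxiliary is used.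

## Route

Step 1
Reactants: 1 (2E,6E)-farnesol
Product: 2 (2R,3R)-2,3-epoxyfarnesol
Conditions: Ti(OiPr)4 (10 mol %), D-(−)-diethyl tartrate (12 mol %), anhydrous t-BuOOH (2 equiv), 4 Å MS, CH2Cl2, −20 °C
Reagents that add atoms: tert-butyl hydroperoxide, CC(C)(C)OO
Why: Sharpless asymmetric epoxidation reacts only at the allylic C2=C3 alkene, and with the D-(−)-tartrate ligand oxygen should be delivered to the face that gives the (2R,3R)-epoxide, whose tertiary carbon becomes C13 of the target.

Step 2
Reactants: 2 (2R,3R)-2,3-epoxyfarnesol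
Product: 4 (3R,6E)-nerolidol, via epoxy iodide 3 (not isolated)
Conditions: PPh3, I2, imidazole, THF, 0 °C; then Zn dust, AcOH, 0 °C → rt (crude iodide not purified)
Reagents that add atoms: none
Why: Appel-type iodination of the primary alcohol followed by zinc-induced reductive β-elimination of the 2,3-epoxy iodide opens the epoxide to the tertiary allylic alcohol without breaking the C3–O bond, so the epoxide configuration is carried over as (3R).

Step 3
Reactants: 4 (3R,6E)-nerolidol
Product: 5 (3R,6E)-nerolidol tert-butyldimethylsilyl ether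
Conditions: TBSOTf, 2,6-lutidine, CH2Cl2, 0 °C
Reagents that add atoms: tert-butyldimethylsilyl trifluoromethanesulfonate, CC(C)(C)[Si](C)(C)OS(=O)(=O)C(F)(F)F
Why: Silyl triflate silylation protects the hindered tertiary allylic alcohol as a robust ether, so that in step 8 it can neither ionise under Lewis acid nor trap the oxidised C8 centre as a cyclic ether; no stereocentre is touched.

Step 4
Reactants: 5 (3R,6E)-nerolidol tert-butyldimethylsilyl ether
Product: 6 (2E,6E,10R)-10-(tert-butyldimethylsilyloxy)-2,6,10-trimethyldodeca-2,6,11-trien-1-ol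
Conditions: SeO2 (0.3 equiv), t-BuOOH (3 equiv), salicylic acid (0.1 equiv), CH2Cl2, 0 °C → rt
Reagents that add atoms: selenium dioxide, O=[Se]=O (catalytic oxygen carrier); tert-butyl hydroperoxide, CC(C)(C)OO (terminal oxygen source)
Why: SeO2-catalysed allylic oxidation (ene reaction, then [2,3]-sigmatropic shift) should attack the terminal, most electron-rich trisubstituted alkene at its (E)-methyl group, giving the (E)-allylic alcohol that fixes the later C5=C10 geometry.

Step 5
Reactants: 6 (2E,6E,10R)-10-(tert-butyldimethylsilyloxy)-2,6,10-trimethyldodeca-2,6,11-trien-1-ol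
Product: 7 (2E,6E,10R)-1-bromo-10-(tert-butyldimethylsilyloxy)-2,6,10-trimethyldodeca-2,6,11-triene
Conditions: CBr4, PPh3, CH2Cl2, −20 → 0 °C
Reagents that add atoms: carbon tetrabromide, BrC(Br)(Br)Br
Why: Appel bromination converts the primary allylic alcohol into the bromide by SN2 displacement under neutral conditions that leave the silyl ether and both alkene geometries unchanged.

Step 6
Reactants: 8 (+)-8-phenylmenthol; 9 methyl acetoacetate
Product: 10 (1S,2R,5S)-8-phenylmenthyl 3-oxobutanoate
Conditions: DMAP (0.2 equiv), toluene, reflux, methanol removed over 4 Å MS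
Reagents that add atoms: none
Why: DMAP-catalysed transesterification of a β-keto ester with the hindered secondary alcohol is driven by removal of methanol and leaves the three auxiliary stereocentres untouched.

Step 7
Reactants: 10 (1S,2R,5S)-8-phenylmenthyl 3-oxobutanoate; 7 (2E,6E,10R)-1-bromo-10-(tert-butyldimethylsilyloxy)-2,6,10-trimethyldodeca-2,6,11-triene
Product: 12 (1S,2R,5S)-8-phenylmenthyl (6E,10E,14R)-14-(tert-butyldimethylsilyloxy)-6,10,14-trimethyl-3-oxohexadeca-6,10,15-trienoate, via acetoacetate dianion 11 (not isolated)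
Conditions: NaH (1.1 equiv), THF, 0 °C; n-BuLi (1.05 equiv), 0 °C; then 7, 0 °C → rt; aqueous work-up
Reagents that add atoms: none
Why: γ-Alkylation of the acetoacetate dianion: the more basic terminal carbanion displaces the primary allylic bromide by SN2, which assembles the whole acyclic chain with both (E)-alkenes and the C13 centre intact.

Step 8
Reactants: 12 (1S,2R,5S)-8-phenylmenthyl (6E,10E,14R)-14-(tert-butyldimethylsilyloxy)-6,10,14-trimethyl-3-oxohexadeca-6,10,15-trienoate
Product: 16 C4-unmethylated bicyclic β-keto ester (auxiliary ester of (13R)-13-silyloxy-3-oxolabda-8(17),14-diene lacking the C4 methyl), via C4 radical 13 (not isolated), via monocyclic C10 radical 14 (not isolated), via bicyclic C8 radical 15 (not isolated)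
Conditions: Mn(OAc)3·2H2O (2.2 equiv), Cu(OAc)2·H2O (1.0 equiv), Yb(OTf)3 (1.0 equiv), degassed CF3CH2OH, −5 → 0 °C, Ar
Reagents that add atoms: none
Why: Mn(OAc)3 oxidises the Yb-chelated enol of 12 to the electrophilic C4 radical 13, which closes ring A by 6-endo-trig attack on C5; the tertiary C10 radical 14 then closes ring B by 6-endo-trig attack on C9 (the C9–C10 bond), and the tertiary C8 radical 15 is captured by Cu(OAc)2 and loses a C17 hydrogen by β-hydride elimination to give the exocyclic C8=C17 alkene. The closest known reaction type is the oxidative free-radical polyene cyclisation of unsaturated β-keto esters with trivalent manganese and divalent copper, including the lanthanide-triflate-assisted variant steered by an 8-phenylmenthyl ester. Both closures are 6-endo rather than 5-exo because the proximal alkene carbons C10 and C8 carry methyl groups, so attack at the distal CH carbon gives a tertiary radical each time. The all-chair transition state with two (E)-alkenes should set the trans ring fusion (5α-H, 10β-CH3) and the equatorial C9 side chain (9α-H), while the absolute sense comes from the auxiliary, whose phenyl ring covers one face of the planar chelated radical so that C5 adds to the open face. C4 emerges as an enolisable CH with the ester equatorial and is fixed in step 9, and C13 is not involved. The step needs exocyclic rather than endocyclic alkene formation and no engagement of the vinyl group: the first is the usual preference of the copper-mediated elimination for the unhindered methyl hydrogens, and the second follows because the tertiary C8 radical adds only slowly to a monosubstituted alkene flanked by the quaternary C13 and is oxidised first.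

Step 9
Reactants: 16 C4-unmethylated bicyclic β-keto ester
Product: 17 (1S,2R,5S)-8-phenylmenthyl (13R)-13-(tert-butyldimethylsilyloxy)-3-oxolabda-8(17),14-dien-19-oate
Conditions: K2CO3 (3 equiv), MeI (5 equiv), acetone, 45 °C
Reagents that add atoms: iodomethane, CI
Why: C-Methylation of the β-keto ester enolate should occur on the α face, anti to the axial C10 methyl group and to the phenyl ring of the auxiliary (a matched pair), which places the new methyl equatorial (C18) and the ester axial (C19) and so sets the C4 quaternary centre.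

Step 10
Reactants: 17 (1S,2R,5S)-8-phenylmenthyl (13R)-13-(tert-butyldimethylsilyloxy)-3-oxolabda-8(17),14-dien-19-oate
Product: 18 (1S,2R,5S)-8-phenylmenthyl (13R)-13-(tert-butyldimethylsilyloxy)-3β-hydroxylabda-8(17),14-dien-19-oate
Conditions: NaBH4, MeOH/THF (1:1), 0 °C
Reagents that add atoms: none
Why: NaBH4 reduces only the ketone (the hindered ester is inert), with axial hydride delivery from the α face expected to give the equatorial 3β-alcohol; the C3 configuration is of no consequence because the centre is removed in step 12.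

Step 11
Reactants: 18 (1S,2R,5S)-8-phenylmenthyl (13R)-13-(tert-butyldimethylsilyloxy)-3β-hydroxylabda-8(17),14-dien-19-oate
Product: 19 (1S,2R,5S)-8-phenylmenthyl (13R)-13-(tert-butyldimethylsilyloxy)-3β-(phenoxythiocarbonyloxy)labda-8(17),14-dien-19-oate
Conditions: PhOC(S)Cl (2 equiv), pyridine, DMAP (0.2 equiv), CH2Cl2, rt → 40 °C
Reagents that add atoms: O-phenyl chlorothionoformate, S=C(Cl)Oc1ccccc1
Why: DMAP-catalysed acylation gives the Barton–McCombie precursor without forming a metal alkoxide that could trigger retro-aldol cleavage of the β-hydroxy ester.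

Step 12
Reactants: 19 (1S,2R,5S)-8-phenylmenthyl (13R)-13-(tert-butyldimethylsilyloxy)-3β-(phenoxythiocarbonyloxy)labda-8(17),14-dien-19-oate
Product: 20 (1S,2R,5S)-8-phenylmenthyl (13R)-13-(tert-butyldimethylsilyloxy)labda-8(17),14-dien-19-oate
Conditions: Bu3SnH (2 equiv), AIBN (0.2 equiv), toluene, 100 °C
Reagents that add atoms: none
Why: Barton–McCombie deoxygenation: the stannyl radical adds to the thiocarbonyl sulfur, β-scission releases the secondary C3 radical, which has no alkene within cyclisation range and is reduced by Bu3SnH to the C3 methylene.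

Step 13
Reactants: 20 (1S,2R,5S)-8-phenylmenthyl (13R)-13-(tert-butyldimethylsilyloxy)labda-8(17),14-dien-19-oate
Product: 21 (13R)-13-(tert-butyldimethylsilyloxy)labda-8(17),14-dien-19-ol
Conditions: LiAlH4 (4 equiv), THF, reflux; aqueous NaOH work-up
Reagents that add atoms: none
Why: LiAlH4 reduces the hindered axial ester to the primary C19 alcohol and releases the auxiliary for recovery, while the silyl ether and the isolated alkenes are inert to hydride.

Step 14
Reactants: 21 (13R)-13-(tert-butyldimethylsilyloxy)labda-8(17),14-dien-19-ol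
Product: 22 (13R)-labda-8(17),14-diene-13,19-diol
Conditions: TBAF (3 equiv), THF, 45 °C
Reagents that add atoms: none
Why: Fluoride cleaves the tertiary silyl ether by attack at silicon, so the C13–O bond and the (13R) configuration are untouched.

Step 15
Reactants: 22 (13R)-labda-8(17),14-diene-13,19-diol; 23 tigloyl chloride
Product: 24 (13R)-13-hydroxylabda-8(17),14-dien-19-yl (E)-2-methylbut-2-enoate
Conditions: pyridine, DMAP (0.2 equiv), CH2Cl2, 0 °C → rt
Reagents that add atoms: none
Why: DMAP-catalysed acylation should esterify the primary C19 hydroxyl while the tertiary allylic C13 hydroxyl is too hindered to react under these conditions, and pyridine rather than a trialkylamine avoids vinylketene formation so that the (E)-geometry of the acyl group is kept.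

## Compound list

1 | (2E,6E)-farnesol | CC(C)=CCC/C(C)=C/CC/C(C)=C/CO | starting material
2 | (2R,3R)-2,3-epoxyfarnesol, [(2R,3R)-3-[(3E)-4,8-dimethylnona-3,7-dien-1-yl]-3-methyloxiran-2-yl]methanol | OC[C@H]1O[C@]1(C)CC/C=C(\C)CCC=C(C)C | intermediate
3 | epoxy iodide, (2S,3R)-2-(iodomethyl)-3-methyl-3-[(3E)-4,8-dimethylnona-3,7-dien-1-yl]oxirane (not isolated) | IC[C@H]1O[C@]1(C)CC/C=C(\C)CCC=C(C)C | intermediate
4 | (3R,6E)-nerolidol | C=C[C@](C)(O)CC/C=C(\C)CCC=C(C)C | intermediate
5 | (3R,6E)-nerolidol tert-butyldimethylsilyl ether | C=C[C@](C)(O[Si](C)(C)C(C)(C)C)CC/C=C(\C)CCC=C(C)C | intermediate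
6 | (2E,6E,10R)-10-(tert-butyldimethylsilyloxy)-2,6,10-trimethyldodeca-2,6,11-trien-1-ol | C=C[C@](C)(O[Si](C)(C)C(C)(C)C)CC/C=C(\C)CC/C=C(\C)CO | intermediate
7 | (2E,6E,10R)-1-bromo-10-(tert-butyldimethylsilyloxy)-2,6,10-trimethyldodeca-2,6,11-triene | C=C[C@](C)(O[Si](C)(C)C(C)(C)C)CC/C=C(\C)CC/C=C(\C)CBr | intermediate
8 | (+)-8-phenylmenthol, (1S,2R,5S)-5-methyl-2-(2-phenylpropan-2-yl)cyclohexan-1-ol | C[C@H]1CC[C@@H]([C@H](C1)O)C(C)(C)c1ccccc1 | starting material
9 | methyl acetoacetate | COC(=O)CC(C)=O | starting material
10 | (1S,2R,5S)-8-phenylmenthyl 3-oxobutanoate | CC(=O)CC(=O)O[C@H]1C[C@@H](C)CC[C@@H]1C(C)(C)c1ccccc1 | intermediate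
11 | sodium lithium dianion of 10 (not isolated) | [Na+].[Li+].[CH2-]C(=O)[CH-]C(=O)O[C@H]1C[C@@H](C)CC[C@@H]1C(C)(C)c1ccccc1 | intermediate
12 | (1S,2R,5S)-8-phenylmenthyl (6E,10E,14R)-14-(tert-butyldimethylsilyloxy)-6,10,14-trimethyl-3-oxohexadeca-6,10,15-trienoate | C=C[C@](C)(O[Si](C)(C)C(C)(C)C)CC/C=C(\C)CC/C=C(\C)CCC(=O)CC(=O)O[C@H]1C[C@@H](C)CC[C@@H]1C(C)(C)c1ccccc1 | intermediate
13 | C4 radical of 12 (radical at the carbon between the two carbonyls; not isolated) | C=C[C@](C)(O[Si](C)(C)C(C)(C)C)CC/C=C(\C)CC/C=C(\C)CCC(=O)[CH]C(=O)O[C@H]1C[C@@H](C)CC[C@@H]1C(C)(C)c1ccccc1 | intermediate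
14 | monocyclic C10 radical (ring A closed, ester and C6 chain equatorial and trans; not isolated) | C=C[C@](C)(O[Si](C)(C)C(C)(C)C)CC/C=C(\C)CC[C@@H]1[C](C)CCC(=O)[C@H]1C(=O)O[C@H]2C[C@@H](C)CC[C@@H]2C(C)(C)c2ccccc2 | intermediate
15 | bicyclic C8 radical (trans-decalin, tertiary radical at C8; not isolated) | C=C[C@](C)(O[Si](C)(C)C(C)(C)C)CC[C@H]1[C](C)CC[C@H]2[C@H](C(=O)O[C@H]3C[C@@H](C)CC[C@@H]3C(C)(C)c3ccccc3)C(=O)CC[C@]12C | intermediate
16 | C4-unmethylated bicyclic β-keto ester: (1S,2R,5S)-8-phenylmenthyl ester of the (13R)-13-(tert-butyldimethylsilyloxy)-3-oxolabda-8(17),14-diene skeleton lacking the C4 methyl; 5α-H, 9α-H, 10β-CH3; keto tautomer with equatorial (4α) ester shown, C4 epimerisable through the enol | C=C[C@](C)(O[Si](C)(C)C(C)(C)C)CC[C@H]1C(=C)CC[C@H]2[C@H](C(=O)O[C@H]3C[C@@H](C)CC[C@@H]3C(C)(C)c3ccccc3)C(=O)CC[C@]12C | intermediate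
17 | (1S,2R,5S)-8-phenylmenthyl (13R)-13-(tert-butyldimethylsilyloxy)-3-oxolabda-8(17),14-dien-19-oate (4α-CH3, 4β-ester) | C=C[C@](C)(O[Si](C)(C)C(C)(C)C)CC[C@H]1C(=C)CC[C@H]2[C@@](C)(C(=O)O[C@H]3C[C@@H](C)CC[C@@H]3C(C)(C)c3ccccc3)C(=O)CC[C@]12C | intermediate
18 | (1S,2R,5S)-8-phenylmenthyl (13R)-13-(tert-butyldimethylsilyloxy)-3β-hydroxylabda-8(17),14-dien-19-oate | C=C[C@](C)(O[Si](C)(C)C(C)(C)C)CC[C@H]1C(=C)CC[C@H]2[C@@](C)(C(=O)O[C@H]3C[C@@H](C)CC[C@@H]3C(C)(C)c3ccccc3)[C@@H](O)CC[C@]12C | intermediate
19 | (1S,2R,5S)-8-phenylmenthyl (13R)-13-(tert-butyldimethylsilyloxy)-3β-(phenoxythiocarbonyloxy)labda-8(17),14-dien-19-oate | C=C[C@](C)(O[Si](C)(C)C(C)(C)C)CC[C@H]1C(=C)CC[C@H]2[C@@](C)(C(=O)O[C@H]3C[C@@H](C)CC[C@@H]3C(C)(C)c3ccccc3)[C@@H](OC(=S)Oc3ccccc3)CC[C@]12C | intermediate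
20 | (1S,2R,5S)-8-phenylmenthyl (13R)-13-(tert-butyldimethylsilyloxy)labda-8(17),14-dien-19-oate | C=C[C@](C)(O[Si](C)(C)C(C)(C)C)CC[C@H]1C(=C)CC[C@H]2[C@@](C)(C(=O)O[C@H]3C[C@@H](C)CC[C@@H]3C(C)(C)c3ccccc3)CCC[C@]12C | intermediate
21 | (13R)-13-(tert-butyldimethylsilyloxy)labda-8(17),14-dien-19-ol | C=C[C@](C)(O[Si](C)(C)C(C)(C)C)CC[C@H]1C(=C)CC[C@H]2[C@@](C)(CO)CCC[C@]12C | intermediate
22 | (13R)-labda-8(17),14-diene-13,19-diol | C=C[C@](C)(O)CC[C@H]1C(=C)CC[C@H]2[C@@](C)(CO)CCC[C@]12C | intermediate
23 | tigloyl chloride, (E)-2-methylbut-2-enoyl chloride | C/C=C(\C)C(Cl)=O | starting material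
24 | (13R)-13-hydroxylabda-8(17),14-dien-19-yl (E)-2-methylbut-2-enoate (4S,5R,9S,10R,13R) | C=C[C@](C)(O)CC[C@H]1C(=C)CC[C@H]2[C@@](C)(COC(=O)/C(C)=C/C)CCC[C@]12C | target

## Step count and risks

Total step count: 15. Longest linear sequence: 14 steps (steps 1–5 and 7–15); step 6 is a one-step side branch.

**Step 8 (key step).** What may go wrong: the C10 radical may be oxidised before ring B closes, the enolisable product may be oxidised further by remaining trivalent manganese, and the copper-mediated elimination may lose its exocyclic preference. The fallback sets out from 12 and returns at 16, and replaces the oxidative cascade by a non-oxidative group-transfer cascade followed by a separate elimination. Compound 12 would be selenenylated at the doubly activated carbon (PhSeCl, pyridine, CH2Cl2, 0 °C) to give the α-phenylselanyl β-keto ester F1. Irradiation (sun lamp) with Yb(OTf)3 in CH2Cl2/THF at −20 °C should then bring about phenylselanyl-group-transfer radical bicyclisation under the same chelate and auxiliary control, the C8 radical taking the selanyl group from the less hindered α face to give the 8α-phenylselanyl bicyclic β-keto ester F2. Oxidation (H2O2, pyridine, CH2Cl2, 0 °C) and syn-elimination of the selenoxide, which should favour the three freely rotating C17 hydrogens, would give 16.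

**Step 4.** What may go wrong: competing allylic oxidation next to the internal trisubstituted alkene and over-oxidation of the product to the enal. The fallback sets out from 5 and returns at 7, and builds the allylic bromide by terminal epoxidation and transposition instead of direct C–H oxidation. Terminal-selective bromohydrin formation (NBS, THF/H2O, 0 °C) would give the bromohydrin F3, and K2CO3 in MeOH would close it to the terminal epoxide F4. Al(OiPr)3 in refluxing toluene should isomerise the epoxide to the secondary allylic alcohol F5 with a 1,1-disubstituted alkene. PBr3 in Et2O at −10 °C would then give, with allylic transposition (SN2′), the thermodynamically favoured primary (E)-bromide 7.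

**Step 13.** What may go wrong: stalled hydride delivery to the axial, neopentyl ester carbonyl shielded by the auxiliary, leading to incomplete reduction or arrest at the aldehyde stage. The fallback sets out from 17 and returns at 21, and moves the ester reduction to the β-keto ester stage. LiAlH4 (THF, 0 °C → rt) on 17 should reduce the ketone first, and the C3 alkoxyaluminate then delivers hydride intramolecularly to the neighbouring ester, giving the 3β,19-diol F6 and the free auxiliary. 1,1′-Thiocarbonyldiimidazole (toluene, 80 °C) would close the six-membered cyclic thionocarbonate F7. Bu3SnH/AIBN (toluene, 100 °C) should cleave it at the secondary C3–O bond (secondary rather than primary radical), and hydrolytic work-up (K2CO3, MeOH) would give alcohol 21.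

Further compounds
F1 | step 8 | (1S,2R,5S)-8-phenylmenthyl (6E,10E,14R)-14-(tert-butyldimethylsilyloxy)-6,10,14-trimethyl-3-oxo-2-(phenylselanyl)hexadeca-6,10,15-trienoate (C2 epimers) | C=C[C@](C)(O[Si](C)(C)C(C)(C)C)CC/C=C(\C)CC/C=C(\C)CCC(=O)C([Se]c1ccccc1)C(=O)O[C@H]1C[C@@H](C)CC[C@@H]1C(C)(C)c1ccccc1
F2 | step 8 | 8α-phenylselanyl bicyclic β-keto ester (16 with C8 saturated, 8β-CH3 and 8α-SePh in place of the exocyclic alkene) | C=C[C@](C)(O[Si](C)(C)C(C)(C)C)CC[C@H]1[C@](C)([Se]c3ccccc3)CC[C@H]2[C@H](C(=O)O[C@H]3C[C@@H](C)CC[C@@H]3C(C)(C)c3ccccc3)C(=O)CC[C@]12C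
F3 | step 4 | terminal bromohydrin of 5, (6E,10R)-3-bromo-10-(tert-butyldimethylsilyloxy)-2,6,10-trimethyldodeca-6,11-dien-2-ol (C3 epimers) | C=C[C@](C)(O[Si](C)(C)C(C)(C)C)CC/C=C(\C)CCC(Br)C(C)(C)O
F4 | step 4 | terminal epoxide of 5, tert-butyl{[(3R,6E)-9-(3,3-dimethyloxiran-2-yl)-3,7-dimethylnona-1,6-dien-3-yl]oxy}dimethylsilane (epoxide epimers) | C=C[C@](C)(O[Si](C)(C)C(C)(C)C)CC/C=C(\C)CCC1OC1(C)C
F5 | step 4 | (6E,10R)-10-(tert-butyldimethylsilyloxy)-2,6,10-trimethyldodeca-1,6,11-trien-3-ol (C3 epimers) | C=C[C@](C)(O[Si](C)(C)C(C)(C)C)CC/C=C(\C)CCC(O)C(C)=C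
F6 | step 13 | (13R)-13-(tert-butyldimethylsilyloxy)labda-8(17),14-diene-3β,19-diol | C=C[C@](C)(O[Si](C)(C)C(C)(C)C)CC[C@H]1C(=C)CC[C@H]2[C@@](C)(CO)[C@@H](O)CC[C@]12C
F7 | step 13 | 3β,19-O-thiocarbonyl derivative (six-membered cyclic thionocarbonate) of F6 | C=C[C@](C)(O[Si](C)(C)C(C)(C)C)CC[C@H]1C(=C)CC[C@H]2[C@@]3(C)COC(=S)O[C@H]3CC[C@]12C
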